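(The runs are calculated with made-up constants; scatter was added.)

- At late times ring stops rising and rides on the substrate still present: the dusk run reads 9.1%, 9.9% and 9.0% of ring around its top. At a top, ring is made as fast as it is used, so ring over substrate there, 0.268 at 3.00 h, is our tracking ratio, a quasi-steady reading at 25 °C that carries the scatter of 1 percentage point.

| flask | substrate | temperature | remark | time |
|---|---|---|---|---|
| autumn | 0.75 M | −5 °C | run made earlier |  |
| dusk | 3 M | 25 °C | run made earlier |  |
| green | 1.5 M | 25 °C |  | 6.0 h |
| ochre | 1.5 M | 0 °C |  | 6.0 h |
| red | 1.5 M | 50 °C |  | 6.0 h |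
| amber | 1.5 M |  | at 0 °C until 2.0 h, from then on at 50 °C | 6.0 h |

| run | time / h | ring / % | substrate / % |
|---|---|---|---|
| autumn | 1.00 | 1.5 | 99.8 |
| autumn | 2.00 | 0 | 98.9 |
| autumn | 4.00 | 1.6 | 96.6 |
| autumn | 8.00 | 1.2 | 96.3 |
| autumn | 20.0 | 4.3 | 90.5 |
| dusk | 0.667 | 2.8 | 73.2 |
| dusk | 1.33 | 6.2 | 55.8 |
| dusk | 2.00 | 9.1 | 45.2 |
| dusk | 3.00 | 9.9 | 37.0 |
| dusk | 4.00 | 9.0 | 29.7 |

(scatter of a reading: 1 percentage point)

- in percentages every species weighs as the substrate in it: one open dimer counts as two
- steps under discussion: substrate <-> ring; 2 substrate -> open dimer; ring -> over-reaction product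

- the best flask by amount of ring, in percent of the substrate charged; "all alike" if 1.5 percentage points covers them all (green / ochre / red / amber / all alike)
- amount of ring at the end, in percent of the substrate charged, green
- amount of ring at the end, in percent of the substrate charged, ochre
- amount of ring at the end, in percent of the substrate charged, red
- amount of ring at the end, in percent of the substrate charged, amber

- First extreme, no ring lost: the autumn run makes 0.00226 /h of ring on its mean substrate, so 6.0 h gives 1.36%. We expect ochre slightly above this, since it is warmer than autumn.
- Second extreme, ring fully tracking: ring is the ratio times the substrate left, so we expect small values in red and amber, if heat leaves little substrate by the end.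
- Green lies between these. Dimerisation is second-order, so at half the charge and twice the time, green should reach the dusk substrate of 37.0%, and tracking gives a floor of 9.92%.
- The early dusk rise gives 0.0598 /h, so a no-loss green has a ceiling of 24.6%.
- Going round once more, the ratio and this rate give ring a loss half-life of 3.10 h, about half of green's time, so ring lags its substrate. Putting in the earlier substrate, the nearest dusk reading of 55.8%, gives our 14.9% for green.
- The forecast names green, with 11% for green, 2.6% for ochre, 1.5% for red and 2% for amber, holding that “temperature barely changes selectivity”. Our green stands above its figure.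

    substrate ⇌ ring (K = 0.566, k = 0.0806 /h, Ea = 91.0 kJ/mol, ΔH = −38.0 kJ/mol)
    2 substrate → open dimer (k = 0.0814 /M/h, Ea = 78.0 kJ/mol)
    ring → over-reaction product (k = 0.0655 /h, Ea = 103 kJ/mol)
    (constants at 25 °C)

- Green leads with 13.6%, against 1.59% in ochre, 0.442% in red and 0.823% in amber; a run putting another flask above green, or all four flasks within 1.5 points, would overturn the forecast's choice, and green's ring is passing, at 1.74% after 60.0 h. In amber, the relaxation half-life of substrate and ring by that step alone at 50 °C is 0.0741 h, short against 6.0 h. Ring over substrate in amber is 0.149 at 6.00 h and 0.164 in the same flask read at 2.5 h, both below the 0.268 read at 25 °C.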